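Numbering: flavanone numbering for rings A–C. The C8 side chain is C1''–C7'', counted from the styryl CH, so C3'' sits on C8 and the OH sits on C5''.
Cuts, in retrosynthetic order: O1–C2 (ring C), C4–C4a (aryl ketone), C5''–H (ketone reduction), then C3''–C4'' together with a ring A oxygen–C5'' bond (a temporary 4H-chromene), and last C2''–C3''.
Enabling feature: C8 of ring A lies between two phenolic oxygens (7-OH and O1). Its substituent carbon C3'' is benzylic, allylic and 1,3 to oxygenated C5''. O–C7–C8–C3'' can therefore be unmasked as a vinyl ortho-quinone methide, and C4''=C5'' as the enol of a β-ketoester.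
Forward order: ring A aldehyde 6 and a styryllithium give carbinol 9. Carbinol 9 and ketoester 12 close the pyran ring of chromene 15. The pyran is reopened (17), ring A is brominated and acylated (23), and ring C closes last (25).
From step 11 until the acyl group arrives, both oxygens flanking C8 carry MOM. It is therefore immaterial which oxygen served in the methide and which ring A CH is functionalised.
Stereochemistry: C3'' comes from the chiral phosphoric acid (step 8), C5'' from the CBS catalyst (step 12), and C2 from a cinchona thiourea (step 16). Both E alkenes come from Takai and Horner–Wadsworth–Emmons olefinations.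

Key step: step 8

Assumption: the absolute sense of induction in steps 8 and 16 is assigned by analogy with simpler substrates; if either runs the other way, the enantiomeric acid or the quinine-derived pseudoenantiomeric thiourea is used and nothing else changes.

Step 1
Reactants: 1 4-hydroxybenzaldehyde
Product: 2 4-(methoxymethoxy)benzaldehyde
Conditions: MOMCl, i-Pr2NEt, CH2Cl2, 0 °C to rt
Reagents that add atoms: chloromethyl methyl ether (MOMCl), COCCl
Why: Williamson-type O-alkylation of the phenol gives an acetal ether that tolerates the organolithium, hydride and basic steps ahead and can be shed under mild acid at the end.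

Step 2
Reactants: 2 4-(methoxymethoxy)benzaldehyde
Product: 3 1-[(E)-2-iodoethenyl]-4-(methoxymethoxy)benzene
Conditions: CHI3, CrCl2, THF, 0 °C
Reagents that add atoms: iodoform, IC(I)I
Why: The Takai olefination of an aromatic aldehyde gives the (E)-alkenyl iodide by addition of the geminal dichromium reagent and elimination, and the MOM ether is inert to divalent chromium.

Step 3
Reactants: 4 2,4,6-trihydroxybenzaldehyde
Product: 5 2,6-dihydroxy-4-methoxybenzaldehyde
Conditions: MeI (1 equiv), K2CO3 (1 equiv), acetone, rt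
Reagents that add atoms: iodomethane, CI
Why: In this regioselective Williamson methylation the 2- and 6-hydroxyls are held in hydrogen bonds to the formyl oxygen, so one equivalent of base and MeI should alkylate the more acidic, unchelated 4-OH.

Step 4
Reactants: 5 2,6-dihydroxy-4-methoxybenzaldehyde
Product: 6 2-hydroxy-4-methoxy-6-(methoxymethoxy)benzaldehyde
Conditions: MOMCl (1 equiv), i-Pr2NEt, CH2Cl2, 0 °C
Reagents that add atoms: chloromethyl methyl ether (MOMCl), COCCl
Why: Once one of the two equivalent ortho hydroxyls is alkylated, the other is locked in a strong hydrogen bond to the aldehyde, so O-alkylation should stop at the monoether, as is usual for 2,6-dihydroxyaryl carbonyl compounds.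

Step 5
Reactants: 3 1-[(E)-2-iodoethenyl]-4-(methoxymethoxy)benzene; 6 2-hydroxy-4-methoxy-6-(methoxymethoxy)benzaldehyde
Product: 9 rac-2-{(2E)-1-hydroxy-3-[4-(methoxymethoxy)phenyl]prop-2-en-1-yl}-5-methoxy-3-(methoxymethoxy)phenol, via styryllithium 7 (not isolated), via sodium phenoxide 8 (not isolated)
Conditions: 3, t-BuLi (2 equiv), Et2O, −78 °C; separately 6, NaH, THF, 0 °C; combine at −78 °C, warm to −20 °C; sat. aq NH4Cl; used crude, kept cold
Reagents that add atoms: none
Why: Iodine–lithium exchange with retention of the E geometry, followed by 1,2-addition of the alkenyllithium to the pre-deprotonated salicylaldehyde, is the standard entry to ortho-hydroxybenzylic alcohols, and the racemic carbinol centre does not matter because step 8 erases it.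

Step 6
Reactants: 10 4-(4-hydroxyphenyl)butan-2-one (raspberry ketone)
Product: 11 4-[4-(methoxymethoxy)phenyl]butan-2-one
Conditions: MOMCl, i-Pr2NEt, CH2Cl2, 0 °C to rt
Reagents that add atoms: chloromethyl methyl ether (MOMCl), COCCl
Why: Williamson-type O-alkylation masks the phenol before the strongly basic acylation that follows.

Step 7
Reactants: 11 4-[4-(methoxymethoxy)phenyl]butan-2-one
Product: 12 allyl 5-[4-(methoxymethoxy)phenyl]-3-oxopentanoate
Conditions: NaH (2.5 equiv), diallyl carbonate, THF, reflux; AcOH quench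
Reagents that add atoms: diallyl carbonate, C=CCOC(=O)OCC=C
Why: The crossed Claisen C-acylation of a methyl ketone with a dialkyl carbonate takes place, under these reversible conditions, at the less hindered methyl carbon and is driven by formation of the stabilised sodium enolate, so the allyl ester is installed directly.

Step 8
Reactants: 9 rac-2-{(2E)-1-hydroxy-3-[4-(methoxymethoxy)phenyl]prop-2-en-1-yl}-5-methoxy-3-(methoxymethoxy)phenol; 12 allyl 5-[4-(methoxymethoxy)phenyl]-3-oxopentanoate
Product: 15 allyl (4S)-7-methoxy-5-(methoxymethoxy)-2-{2-[4-(methoxymethoxy)phenyl]ethyl}-4-{(E)-2-[4-(methoxymethoxy)phenyl]ethenyl}-4H-chromene-3-carboxylate, via vinyl ortho-quinone methide 13 (not isolated), via hemiketal 14 (not isolated)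
Conditions: (R)-TRIP [(R)-3,3'-bis(2,4,6-triisopropylphenyl)-1,1'-binaphthyl-2,2'-diyl hydrogen phosphate] (10 mol %), 12 (2 equiv), 4 Å MS, CHCl3, 0 °C, slow addition of 9; then TsOH·H2O (5 mol %), 40 °C
Reagents that add atoms: none
Why: The phosphoric acid ionises the carbinol of 9, which is benzylic, allylic and activated by the ortho-hydroxy and para-methoxy groups; this erases the racemic centre and gives the hydrogen-bonded vinyl ortho-quinone methide 13, to whose C3'' the enol of 12, held by the phosphoryl oxygen of the same catalyst, adds through C4'' with rearomatisation of ring A. The liberated phenol then adds to the C5'' ketone (6-exo-trig hemiketalisation to 14), and acid-promoted loss of water gives the conjugated 4H-chromene 15, so one ring and the C3''–C4'' and O–C5'' bonds arise in one flask. The closest known reaction type is the chiral-phosphoric-acid-catalysed conjugate addition and cyclodehydration of 1,3-dicarbonyl compounds with ortho-quinone methides generated in situ from ortho-hydroxybenzyl alcohols. C3'' is the only new stereocentre, and its S configuration is fixed by the 3,3'-aryl pockets of the catalyst, which expose one face of the bound methide to the bound enol. The step needs 1,4- rather than 1,6-addition (attack at C1'') and must outrun self-alkylation of the electron-rich ring A: two-point binding places the enol next to C3'', attack there restores the aromaticity of ring A while keeping the styrene conjugated, and slow addition of 9 into excess 12 keeps the methide dilute. The main side path is oxa-6π closure of 13 to a 2-aryl-2H-chromene, but its C–O bond is benzylic to a para-alkoxyphenyl ring and vinylogously benzylic to ring A, so it should re-ionise under the same acid and drain into the irreversible C–C bond formation.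

Step 9
Reactants: 15 allyl (4S)-7-methoxy-5-(methoxymethoxy)-2-{2-[4-(methoxymethoxy)phenyl]ethyl}-4-{(E)-2-[4-(methoxymethoxy)phenyl]ethenyl}-4H-chromene-3-carboxylate
Product: 17 (5S,6E)-5-[2-hydroxy-4-methoxy-6-(methoxymethoxy)phenyl]-1,7-bis[4-(methoxymethoxy)phenyl]hept-6-en-3-one, via chromene-3-carboxylic acid 16 (not isolated)
Conditions: Pd(PPh3)4 (5 mol %), morpholine (3 equiv), THF, rt; then AcOH–H2O 4:1, 60 °C
Reagents that add atoms: water, O
Why: Tsuji–Trost deallylation with zerovalent palladium frees the acid under neutral conditions and so turns the unreactive push–pull alkene into a carboxylate-bearing enol ether that the warm acetate buffer protonates at C4'', after which decarboxylation and enol ether hydrolysis follow (hydrolytic decarboxylation of a β-alkoxyacrylic acid), while the less basic styrene and the aryl MOM ethers should persist and C3'' is not touched.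

Step 10
Reactants: 17 (5S,6E)-5-[2-hydroxy-4-methoxy-6-(methoxymethoxy)phenyl]-1,7-bis[4-(methoxymethoxy)phenyl]hept-6-en-3-one
Product: 18 (5S,6E)-5-[3-bromo-2-hydroxy-4-methoxy-6-(methoxymethoxy)phenyl]-1,7-bis[4-(methoxymethoxy)phenyl]hept-6-en-3-one
Conditions: NBS (1 equiv), i-Pr2NH (10 mol %), CH2Cl2, −78 °C
Reagents that add atoms: N-bromosuccinimide, O=C1CCC(=O)N1Br
Why: In this electrophilic aromatic bromination the free phenol makes ring A far more nucleophilic than the styrene or the outer rings, the amine-mediated NBS protocol directs ortho to the hydroxyl, and attack at the other ring A CH would be harmless because both isomers give 19 in step 11.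

Step 11
Reactants: 18 (5S,6E)-5-[3-bromo-2-hydroxy-4-methoxy-6-(methoxymethoxy)phenyl]-1,7-bis[4-(methoxymethoxy)phenyl]hept-6-en-3-one
Product: 19 (5S,6E)-5-[3-bromo-4-methoxy-2,6-bis(methoxymethoxy)phenyl]-1,7-bis[4-(methoxymethoxy)phenyl]hept-6-en-3-one
Conditions: MOMCl, i-Pr2NEt, CH2Cl2, 0 °C to rt
Reagents that add atoms: chloromethyl methyl ether (MOMCl), COCCl
Why: O-alkylation of the phenol traps the open keto form out of its hemiketal equilibrium and makes the two oxygens flanking C8 alike, giving a single bromide ready for reduction and metalation.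

Step 12
Reactants: 19 (5S,6E)-5-[3-bromo-4-methoxy-2,6-bis(methoxymethoxy)phenyl]-1,7-bis[4-(methoxymethoxy)phenyl]hept-6-en-3-one
Product: 20 (3S,5S,6E)-5-[3-bromo-4-methoxy-2,6-bis(methoxymethoxy)phenyl]-1,7-bis[4-(methoxymethoxy)phenyl]hept-6-en-3-ol
Conditions: (R)-Me-CBS oxazaborolidine (20 mol %), catecholborane (2 equiv), toluene, −78 to −40 °C; MeOH, then aq NaOH wash
Reagents that add atoms: none
Why: In the Corey–Bakshi–Shibata reduction the β-branched C4'' arm (carrying the 2,6-disubstituted ring A and the styryl group) acts as the large substituent and the CH2CH2Ar arm as the small one, so the (R)-oxazaborolidine should deliver hydride to the face that gives the 5''S alcohol, syn to C3'', while catecholborane at low temperature leaves the styrene untouched.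

Step 13
Reactants: 2 4-(methoxymethoxy)benzaldehyde
Product: 21 (2E)-N-methoxy-N-methyl-3-[4-(methoxymethoxy)phenyl]prop-2-enamide
Conditions: (EtO)2P(O)CH2C(O)N(OMe)Me, LiCl, DBU, MeCN, rt
Reagents that add atoms: diethyl {2-[methoxy(methyl)amino]-2-oxoethyl}phosphonate, CCOP(=O)(CC(=O)N(C)OC)OCC
Why: The Horner–Wadsworth–Emmons olefination under Masamune–Roush conditions with a stabilised phosphonate gives the (E)-cinnamoyl Weinreb amide in one operation.

Step 14
Reactants: 20 (3S,5S,6E)-5-[3-bromo-4-methoxy-2,6-bis(methoxymethoxy)phenyl]-1,7-bis[4-(methoxymethoxy)phenyl]hept-6-en-3-ol; 21 (2E)-N-methoxy-N-methyl-3-[4-(methoxymethoxy)phenyl]prop-2-enamide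
Product: 23 (2E)-1-{3-[(1E,3S,5S)-5-hydroxy-1,7-bis[4-(methoxymethoxy)phenyl]hept-1-en-3-yl]-6-methoxy-2,4-bis(methoxymethoxy)phenyl}-3-[4-(methoxymethoxy)phenyl]prop-2-en-1-one, via dilithio species 22 (not isolated)
Conditions: n-BuLi (2.1 equiv), THF, −78 °C; then 21, −78 to 0 °C; sat. aq NH4Cl
Reagents that add atoms: none
Why: Bromine–lithium exchange at −78 °C is faster than deprotonation of the acidic C3''–H, the alcohol travels as its lithium alkoxide, and the aryllithium adds 1,2 to the Weinreb amide, whose chelated tetrahedral adduct collapses to the enone only on quench (Weinreb ketone synthesis).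

Step 15
Reactants: 23 (2E)-1-{3-[(1E,3S,5S)-5-hydroxy-1,7-bis[4-(methoxymethoxy)phenyl]hept-1-en-3-yl]-6-methoxy-2,4-bis(methoxymethoxy)phenyl}-3-[4-(methoxymethoxy)phenyl]prop-2-en-1-one
Product: 24 (2E)-1-{2-hydroxy-3-[(1E,3S,5S)-5-hydroxy-1,7-bis[4-(methoxymethoxy)phenyl]hept-1-en-3-yl]-6-methoxy-4-(methoxymethoxy)phenyl}-3-[4-(methoxymethoxy)phenyl]prop-2-en-1-one
Conditions: MgBr2·OEt2 (3 equiv), Et2O–CH2Cl2, 0 °C to rt; aq work-up
Reagents that add atoms: none
Why: In this chelation-assisted acetal cleavage, magnesium bound between the carbonyl oxygen and the neighbouring acetal oxygens activates only the MOM ether ortho to the ketone, the resulting phenol is stabilised by its hydrogen bond, and the four remote aryl MOM ethers are not activated.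

Step 16
Reactants: 24 (2E)-1-{2-hydroxy-3-[(1E,3S,5S)-5-hydroxy-1,7-bis[4-(methoxymethoxy)phenyl]hept-1-en-3-yl]-6-methoxy-4-(methoxymethoxy)phenyl}-3-[4-(methoxymethoxy)phenyl]prop-2-en-1-one
Product: 25 (2S)-8-[(1E,3S,5S)-5-hydroxy-1,7-bis[4-(methoxymethoxy)phenyl]hept-1-en-3-yl]-5-methoxy-7-(methoxymethoxy)-2-[4-(methoxymethoxy)phenyl]-2,3-dihydro-4H-chromen-4-one
Conditions: 9-amino(9-deoxy)-epi-quinidine 3,5-bis(trifluoromethyl)phenyl thiourea (20 mol %), toluene, rt; stopped before equilibration
Reagents that add atoms: none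
Why: In this bifunctional organocatalytic intramolecular oxa-Michael addition (6-endo-trig) of a 2'-hydroxychalcone, the quinuclidine activates the phenol while the thiourea binds the enone carbonyl, so one enone face is attacked and C2 should form as S; the methoxy group ortho to the ketone favours the closed form, and any 2R epimer is a separable diastereomer because C3'' and C5'' are fixed.

Step 17
Reactants: 25 (2S)-8-[(1E,3S,5S)-5-hydroxy-1,7-bis[4-(methoxymethoxy)phenyl]hept-1-en-3-yl]-5-methoxy-7-(methoxymethoxy)-2-[4-(methoxymethoxy)phenyl]-2,3-dihydro-4H-chromen-4-one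
Product: 26 (2S)-7-hydroxy-8-[(1E,3S,5S)-5-hydroxy-1,7-bis(4-hydroxyphenyl)hept-1-en-3-yl]-2-(4-hydroxyphenyl)-5-methoxy-2,3-dihydro-4H-chromen-4-one (target)
Conditions: NaHSO4·SiO2, CH2Cl2, rt; product eluted with EtOAc–MeOH
Reagents that add atoms: none
Why: This mild heterogeneous Brønsted-acid hydrolysis, selective for phenolic MOM ethers, removes all four acetals at room temperature, where the flavanone C2 centre does not epimerise and protonation of the 4-hydroxystyrene (which would let the C5'' hydroxyl close a tetrahydropyran) should not compete.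

Compound list
1 | 4-hydroxybenzaldehyde | O=Cc1ccc(O)cc1 | starting material
2 | 4-(methoxymethoxy)benzaldehyde | COCOc1ccc(C=O)cc1 | intermediate
3 | 1-[(E)-2-iodoethenyl]-4-(methoxymethoxy)benzene | COCOc1ccc(/C=C/I)cc1 | intermediate
4 | 2,4,6-trihydroxybenzaldehyde | O=Cc1c(O)cc(O)cc1O | starting material
5 | 2,6-dihydroxy-4-methoxybenzaldehyde | COc1cc(O)c(C=O)c(O)c1 | intermediate
6 | 2-hydroxy-4-methoxy-6-(methoxymethoxy)benzaldehyde | COCOc1cc(OC)cc(O)c1C=O | intermediate
7 | (E)-2-[4-(methoxymethoxy)phenyl]ethenyllithium | [Li]/C=C/c1ccc(OCOC)cc1 | intermediate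
8 | sodium 2-formyl-5-methoxy-3-(methoxymethoxy)phenolate | [Na+].[O-]c1cc(OC)cc(OCOC)c1C=O | intermediate
9 | rac-2-{(2E)-1-hydroxy-3-[4-(methoxymethoxy)phenyl]prop-2-en-1-yl}-5-methoxy-3-(methoxymethoxy)phenol | COCOc1ccc(/C=C/C(O)c2c(O)cc(OC)cc2OCOC)cc1 | intermediate
10 | 4-(4-hydroxyphenyl)butan-2-one (raspberry ketone) | CC(=O)CCc1ccc(O)cc1 | starting material
11 | 4-[4-(methoxymethoxy)phenyl]butan-2-one | CC(=O)CCc1ccc(OCOC)cc1 | intermediate
12 | allyl 5-[4-(methoxymethoxy)phenyl]-3-oxopentanoate | COCOc1ccc(CCC(=O)CC(=O)OCC=C)cc1 | intermediate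
13 | 3-methoxy-5-(methoxymethoxy)-6-{(2E)-3-[4-(methoxymethoxy)phenyl]prop-2-en-1-ylidene}cyclohexa-2,4-dien-1-one (vinyl ortho-quinone methide, exocyclic geometry open) | O=C1C=C(OC)C=C(OCOC)C1=C/C=C/c1ccc(OCOC)cc1 | intermediate
14 | allyl (4R)-2-hydroxy-7-methoxy-5-(methoxymethoxy)-2-{2-[4-(methoxymethoxy)phenyl]ethyl}-4-{(E)-2-[4-(methoxymethoxy)phenyl]ethenyl}chromane-3-carboxylate (C4 spatially as in 15, descriptor changes by rule only; mixture at C2 and C3; in equilibrium with the open β-ketoester) | COc1cc(OCOC)c2[C@H](/C=C/c3ccc(OCOC)cc3)C(C(=O)OCC=C)C(O)(CCc3ccc(OCOC)cc3)Oc2c1 | intermediate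
15 | allyl (4S)-7-methoxy-5-(methoxymethoxy)-2-{2-[4-(methoxymethoxy)phenyl]ethyl}-4-{(E)-2-[4-(methoxymethoxy)phenyl]ethenyl}-4H-chromene-3-carboxylate | COc1cc(OCOC)c2[C@H](/C=C/c3ccc(OCOC)cc3)C(C(=O)OCC=C)=C(CCc3ccc(OCOC)cc3)Oc2c1 | intermediate
16 | (4S)-7-methoxy-5-(methoxymethoxy)-2-{2-[4-(methoxymethoxy)phenyl]ethyl}-4-{(E)-2-[4-(methoxymethoxy)phenyl]ethenyl}-4H-chromene-3-carboxylic acid | COc1cc(OCOC)c2[C@H](/C=C/c3ccc(OCOC)cc3)C(C(=O)O)=C(CCc3ccc(OCOC)cc3)Oc2c1 | intermediate
17 | (5S,6E)-5-[2-hydroxy-4-methoxy-6-(methoxymethoxy)phenyl]-1,7-bis[4-(methoxymethoxy)phenyl]hept-6-en-3-one (drawn open; in equilibrium with its cyclic hemiketal) | COc1cc(O)c([C@H](/C=C/c2ccc(OCOC)cc2)CC(=O)CCc2ccc(OCOC)cc2)c(OCOC)c1 | intermediate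
18 | (5S,6E)-5-[3-bromo-2-hydroxy-4-methoxy-6-(methoxymethoxy)phenyl]-1,7-bis[4-(methoxymethoxy)phenyl]hept-6-en-3-one | COc1cc(OCOC)c([C@H](/C=C/c2ccc(OCOC)cc2)CC(=O)CCc2ccc(OCOC)cc2)c(O)c1Br | intermediate
19 | (5S,6E)-5-[3-bromo-4-methoxy-2,6-bis(methoxymethoxy)phenyl]-1,7-bis[4-(methoxymethoxy)phenyl]hept-6-en-3-one | COc1cc(OCOC)c([C@H](/C=C/c2ccc(OCOC)cc2)CC(=O)CCc2ccc(OCOC)cc2)c(OCOC)c1Br | intermediate
20 | (3S,5S,6E)-5-[3-bromo-4-methoxy-2,6-bis(methoxymethoxy)phenyl]-1,7-bis[4-(methoxymethoxy)phenyl]hept-6-en-3-ol | COc1cc(OCOC)c([C@H](/C=C/c2ccc(OCOC)cc2)C[C@@H](O)CCc2ccc(OCOC)cc2)c(OCOC)c1Br | intermediate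
21 | (2E)-N-methoxy-N-methyl-3-[4-(methoxymethoxy)phenyl]prop-2-enamide | COCOc1ccc(/C=C/C(=O)N(C)OC)cc1 | intermediate
22 | aryllithium lithium alkoxide derived from 20 (Li in place of Br and of the hydroxyl H) | COc1cc(OCOC)c([C@H](/C=C/c2ccc(OCOC)cc2)C[C@@H](O[Li])CCc2ccc(OCOC)cc2)c(OCOC)c1[Li] | intermediate
23 | (2E)-1-{3-[(1E,3S,5S)-5-hydroxy-1,7-bis[4-(methoxymethoxy)phenyl]hept-1-en-3-yl]-6-methoxy-2,4-bis(methoxymethoxy)phenyl}-3-[4-(methoxymethoxy)phenyl]prop-2-en-1-one | COc1cc(OCOC)c([C@H](/C=C/c2ccc(OCOC)cc2)C[C@@H](O)CCc2ccc(OCOC)cc2)c(OCOC)c1C(=O)/C=C/c1ccc(OCOC)cc1 | intermediate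
24 | (2E)-1-{2-hydroxy-3-[(1E,3S,5S)-5-hydroxy-1,7-bis[4-(methoxymethoxy)phenyl]hept-1-en-3-yl]-6-methoxy-4-(methoxymethoxy)phenyl}-3-[4-(methoxymethoxy)phenyl]prop-2-en-1-one | COc1cc(OCOC)c([C@H](/C=C/c2ccc(OCOC)cc2)C[C@@H](O)CCc2ccc(OCOC)cc2)c(O)c1C(=O)/C=C/c1ccc(OCOC)cc1 | intermediate
25 | (2S)-8-[(1E,3S,5S)-5-hydroxy-1,7-bis[4-(methoxymethoxy)phenyl]hept-1-en-3-yl]-5-methoxy-7-(methoxymethoxy)-2-[4-(methoxymethoxy)phenyl]-2,3-dihydro-4H-chromen-4-one | COc1cc(OCOC)c([C@H](/C=C/c2ccc(OCOC)cc2)C[C@@H](O)CCc2ccc(OCOC)cc2)c2c1C(=O)C[C@@H](c1ccc(OCOC)cc1)O2 | intermediate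
26 | (2S)-7-hydroxy-8-[(1E,3S,5S)-5-hydroxy-1,7-bis(4-hydroxyphenyl)hept-1-en-3-yl]-2-(4-hydroxyphenyl)-5-methoxy-2,3-dihydro-4H-chromen-4-one | COc1cc(O)c([C@H](/C=C/c2ccc(O)cc2)C[C@@H](O)CCc2ccc(O)cc2)c2c1C(=O)C[C@@H](c1ccc(O)cc1)O2 | target

Total step count: 17.
Longest linear sequence: 12 steps (1, 2, 5, 8, 9, 10, 11, 12, 14, 15, 16, 17). The branch through steps 3, 4 and 5 is equally long.

Steps most likely to fail

Step 8.
- What may go wrong: the vinyl quinone methide may close onto its own oxygen at C1'' faster than the bimolecular addition can occur.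
- The enol may attack at the distal carbon C1''.
- Face discrimination may be weak, because the acetal group next to C8 perturbs the methide geometry.
- Fallback: it forms the same two bonds and the same ring but carries C1''–C2'' one oxidation level higher. It sets out from 2, 6 and 12 and returns at 15.
- Aldehyde 2 is homologated with dimethyl (1-diazo-2-oxopropyl)phosphonate and K2CO3 in MeOH (Ohira–Bestmann reaction) to 1-ethynyl-4-(methoxymethoxy)benzene F1.
- n-BuLi converts it into the lithium acetylide F2, which adds to phenoxide 8 (made from 6 as in step 5) to give the racemic propargylic alcohol F3.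
- Under the conditions of step 8, F3 ionises to the alkynyl ortho-quinone methide F4, whose linear substituent cannot reach the oxygen.
- Addition of 12 gives the alkynyl hemiketal F5 and, after dehydration, the 4-alkynyl-4H-chromene F6.
- trans-Hydrosilylation with (EtO)3SiH and [Cp*Ru(MeCN)3]PF6 in CH2Cl2 at 0 °C gives the (Z)-alkenylsilane F7. It is drawn with silicon on C2''; the regioisomer converges.
- Protodesilylation with AgF in aqueous THF–MeOH gives 15.

Step 12.
- What may go wrong: facial discrimination may be poor because both carbonyl substituents begin with a CH2 group, and turnover on the hindered ketone may be slow.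
- Fallback: it replaces reagent control by separation and stereoinversion. It sets out from 19 and returns at 20.
- NaBH4 in MeOH reduces 19 without bias, and the C5'' epimers are separated by chromatography.
- The unwanted (3R,5S)-alcohol F8 is inverted in a Mitsunobu reaction (4-nitrobenzoic acid, PPh3, DIAD, THF) to the (3S,5S)-4-nitrobenzoate F9.
- Methanolysis with K2CO3 in MeOH gives 20, so both halves of the material converge.

Step 16.
- What may go wrong: face selectivity on an unactivated chalcone may be low, and the ratio may erode through reversible ring opening under the basic catalyst.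
- Fallback: it sets C2 by C–C instead of C–O bond formation. It sets out from 20 and returns at 25.
- The dilithio species 22, made as in step 14, is quenched with N-methoxy-N-methylacetamide to give the bis-MOM acetophenone F10.
- MgBr2·OEt2 cleaves the acetal ortho to the ketone to give the 2-hydroxyacetophenone F11.
- N,N-Dimethylformamide dimethyl acetal in warm toluene gives the enaminone F12, and warm AcOH closes it to the chromone F13.
- Rhodium-catalysed asymmetric 1,4-addition of 4-(methoxymethoxy)phenylboronic acid ([Rh(OH)(cod)]2 with an electron-poor MeO-BIPHEP-type diphosphine of the enantiomeric series that gives 2S, in aqueous toluene) then gives 25 under catalyst control.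

Further compounds
F1 | step 8 | 1-ethynyl-4-(methoxymethoxy)benzene | COCOc1ccc(C#C)cc1
F2 | step 8 | lithium [4-(methoxymethoxy)phenyl]acetylide | [Li]C#Cc1ccc(OCOC)cc1
F3 | step 8 | rac-2-{1-hydroxy-3-[4-(methoxymethoxy)phenyl]prop-2-yn-1-yl}-5-methoxy-3-(methoxymethoxy)phenol | COCOc1ccc(C#CC(O)c2c(O)cc(OC)cc2OCOC)cc1
F4 | step 8 | 3-methoxy-5-(methoxymethoxy)-6-{3-[4-(methoxymethoxy)phenyl]prop-2-yn-1-ylidene}cyclohexa-2,4-dien-1-one | O=C1C=C(OC)C=C(OCOC)C1=CC#Cc1ccc(OCOC)cc1
F5 | step 8 | allyl 2-hydroxy-7-methoxy-5-(methoxymethoxy)-2-{2-[4-(methoxymethoxy)phenyl]ethyl}-4-{[4-(methoxymethoxy)phenyl]ethynyl}chromane-3-carboxylate (C4 as in F6, mixture at C2 and C3) | COc1cc(OCOC)c2[C@H](C#Cc3ccc(OCOC)cc3)C(C(=O)OCC=C)C(O)(CCc3ccc(OCOC)cc3)Oc2c1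
F6 | step 8 | allyl (4S)-7-methoxy-5-(methoxymethoxy)-2-{2-[4-(methoxymethoxy)phenyl]ethyl}-4-{[4-(methoxymethoxy)phenyl]ethynyl}-4H-chromene-3-carboxylate | COc1cc(OCOC)c2[C@H](C#Cc3ccc(OCOC)cc3)C(C(=O)OCC=C)=C(CCc3ccc(OCOC)cc3)Oc2c1
F7 | step 8 | allyl (4S)-7-methoxy-5-(methoxymethoxy)-2-{2-[4-(methoxymethoxy)phenyl]ethyl}-4-{(Z)-2-[4-(methoxymethoxy)phenyl]-1-(triethoxysilyl)ethenyl}-4H-chromene-3-carboxylate | COc1cc(OCOC)c2[C@H](/C([Si](OCC)(OCC)OCC)=C/c3ccc(OCOC)cc3)C(C(=O)OCC=C)=C(CCc3ccc(OCOC)cc3)Oc2c1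
F8 | step 12 | (3R,5S,6E)-5-[3-bromo-4-methoxy-2,6-bis(methoxymethoxy)phenyl]-1,7-bis[4-(methoxymethoxy)phenyl]hept-6-en-3-ol | COc1cc(OCOC)c([C@H](/C=C/c2ccc(OCOC)cc2)C[C@H](O)CCc2ccc(OCOC)cc2)c(OCOC)c1Br
F9 | step 12 | (3S,5S,6E)-5-[3-bromo-4-methoxy-2,6-bis(methoxymethoxy)phenyl]-1,7-bis[4-(methoxymethoxy)phenyl]hept-6-en-3-yl 4-nitrobenzoate | COc1cc(OCOC)c([C@H](/C=C/c2ccc(OCOC)cc2)C[C@@H](OC(=O)c2ccc(cc2)[N+](=O)[O-])CCc2ccc(OCOC)cc2)c(OCOC)c1Br
F10 | step 16 | 1-{3-[(1E,3S,5S)-5-hydroxy-1,7-bis[4-(methoxymethoxy)phenyl]hept-1-en-3-yl]-6-methoxy-2,4-bis(methoxymethoxy)phenyl}ethan-1-one | COc1cc(OCOC)c([C@H](/C=C/c2ccc(OCOC)cc2)C[C@@H](O)CCc2ccc(OCOC)cc2)c(OCOC)c1C(C)=O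
F11 | step 16 | 1-{2-hydroxy-3-[(1E,3S,5S)-5-hydroxy-1,7-bis[4-(methoxymethoxy)phenyl]hept-1-en-3-yl]-6-methoxy-4-(methoxymethoxy)phenyl}ethan-1-one | COc1cc(OCOC)c([C@H](/C=C/c2ccc(OCOC)cc2)C[C@@H](O)CCc2ccc(OCOC)cc2)c(O)c1C(C)=O
F12 | step 16 | (2E)-3-(dimethylamino)-1-{2-hydroxy-3-[(1E,3S,5S)-5-hydroxy-1,7-bis[4-(methoxymethoxy)phenyl]hept-1-en-3-yl]-6-methoxy-4-(methoxymethoxy)phenyl}prop-2-en-1-one | COc1cc(OCOC)c([C@H](/C=C/c2ccc(OCOC)cc2)C[C@@H](O)CCc2ccc(OCOC)cc2)c(O)c1C(=O)/C=C/N(C)C
F13 | step 16 | 8-[(1E,3S,5S)-5-hydroxy-1,7-bis[4-(methoxymethoxy)phenyl]hept-1-en-3-yl]-5-methoxy-7-(methoxymethoxy)-4H-chromen-4-one | COc1cc(OCOC)c([C@H](/C=C/c2ccc(OCOC)cc2)C[C@@H](O)CCc2ccc(OCOC)cc2)c2c1C(=O)C=CO2
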